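A direct plan would set C8 and C9 by an Ireland–Claisen rearrangement, extend the product to the trienal A1 and close both rings by a Lewis acid-promoted intramolecular Diels–Alder reaction to the octalin aldehyde A2. C4 would then be made quaternary by enolate methylation to the dimethyl aldehyde A3, the butenolide would be attached by B-alkyl Suzuki coupling to give the butenolide acid A4, and the ring A alkene would be hydrogenated last. Its weakest steps would be:
- the cycloaddition, because the diene terminus that becomes C10 carries an inside methyl group, which disfavours the s-cis conformer;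
- the C-methylation of the hindered aldehyde enolate, because C4 would rest on reagent approach alone, with O-alkylation competing;
- the hydrogenation of the ring A alkene beside the butenolide, which would rest on catalyst discrimination only.

Two silyl groups would add length without complexity.

The route rests on disconnecting C4–C5 and C9–C10 together. It exploits that C4 bears a carboxyl carbon and that C4, C10 and C8 are the branched carbons of a head-to-tail isoprenoid chain, so that every radical of a cascade is tertiary. The acyclic triene β-keto ester 9, with an 8-phenylmenthyl ester as its only stereocontrol element, is closed by oxidative free-radical bicyclisation with Mn(OAc)3 and Cu(OAc)2. One operation forms ring A, then ring B, sets C4 (axial ester), C5, C9 and C10 and leaves the C8=C17 alkene for the hydroxymethyl group. No cycloaddition, no alkylation at C4, no hydrogenation beside the butenolide and no protecting group remain.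

Key step: step 6

Remark: atoms are numbered as in labdanes. Ring A is C1–C5 and C10, ring B is C5–C10; C17 is on C8, C18 (methyl) and C19 (carboxyl) are on C4, C20 is on C10, and C11–C16 form the side chain.

Assumption: under non-chelating conditions the (1R,2S,5R)-8-phenylmenthyl ester is taken to direct bond formation at C4 to the face that leads to the 5α-H, 10β-methyl series. If the opposite sense were found, (1S,2R,5S)-8-phenylmenthol would be used and nothing else would change.

Step 1
Reactants: 1 geranyl acetate [(2E)-3,7-dimethylocta-2,6-dien-1-yl acetate]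
Product: 2 (2E,6E)-8-hydroxy-3,7-dimethylocta-2,6-dien-1-yl acetate
Conditions: SeO2 (0.1 equiv), tBuOOH (2 equiv), salicylic acid (0.1 equiv), CH2Cl2, 0 °C to rt
Reagents that add atoms: selenium dioxide O=[Se]=O; tert-butyl hydroperoxide CC(C)(C)OO
Why: catalytic SeO2 allylic oxidation (ene reaction, then [2,3]-sigmatropic shift) should hydroxylate the (E)-methyl group of the terminal alkene, the 2,3-alkene being deactivated by the allylic acetate.

Step 2
Reactants: 2 (2E,6E)-8-hydroxy-3,7-dimethylocta-2,6-dien-1-yl acetate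
Product: 3 (2E,6E)-2,6-dimethyldeca-2,6,9-trien-1-ol
Conditions: tributyl(vinyl)stannane (1.2 equiv), Pd(dba)2 (3 mol %), LiCl (3 equiv), DMF, rt
Reagents that add atoms: tributyl(vinyl)stannane C=C[Sn](CCCC)(CCCC)CCCC
Why: Stille coupling of the allylic acetate through the π-allylpalladium chloride should deliver the vinyl group to the primary allyl terminus with the (E) alkene kept, the free allylic hydroxyl group not being ionised.

Step 3
Reactants: 3 (2E,6E)-2,6-dimethyldeca-2,6,9-trien-1-ol
Product: 4 (2E,6E)-1-bromo-2,6-dimethyldeca-2,6,9-triene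
Conditions: CBr4, PPh3, CH2Cl2, 0 °C
Reagents that add atoms: tetrabromomethane BrC(Br)(Br)Br
Why: Appel bromination converts the primary allylic alcohol into the bromide under neutral conditions, without allylic transposition or alkene isomerisation.

Step 4
Reactants: 5 ethyl 2-methyl-3-oxobutanoate; 6 (1R,2S,5R)-5-methyl-2-(2-phenylpropan-2-yl)cyclohexan-1-ol [(−)-8-phenylmenthol]
Product: 7 (1R,2S,5R)-5-methyl-2-(2-phenylpropan-2-yl)cyclohexyl 2-methyl-3-oxobutanoate (both C2 epimers)
Conditions: DMAP (0.3 equiv), toluene, reflux, removal of EtOH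
Reagents that add atoms: none
Why: DMAP-catalysed transesterification of the enolisable β-keto ester (through the acylketene) attaches the auxiliary, and the epimeric α-centre is of no consequence.

Step 5
Reactants: 7 (1R,2S,5R)-5-methyl-2-(2-phenylpropan-2-yl)cyclohexyl 2-methyl-3-oxobutanoate; 4 (2E,6E)-1-bromo-2,6-dimethyldeca-2,6,9-triene
Product: 9 (1R,2S,5R)-5-methyl-2-(2-phenylpropan-2-yl)cyclohexyl (6E,10E)-2,6,10-trimethyl-3-oxotetradeca-6,10,13-trienoate (both C2 epimers), via sodium lithium dienolate 8 (not isolated)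
Conditions: NaH, THF, 0 °C; nBuLi, 0 °C; 4, 0 °C to rt
Reagents that add atoms: none
Why: acetoacetate dianion alkylation at the terminal γ-carbon by SN2 at the primary allylic bromide forms the C1–C2 bond and completes the carbon chain with both (E) alkenes intact.

Step 6
Reactants: 9 (1R,2S,5R)-5-methyl-2-(2-phenylpropan-2-yl)cyclohexyl (6E,10E)-2,6,10-trimethyl-3-oxotetradeca-6,10,13-trienoate
Product: 13 (1R,2S,5R)-5-methyl-2-(2-phenylpropan-2-yl)cyclohexyl (1R,4aR,5S,8aR)-1,4a-dimethyl-6-methylidene-2-oxo-5-(prop-2-en-1-yl)decahydronaphthalene-1-carboxylate, via C4 radical 10 (not isolated), via monocyclic C10 radical 11 (not isolated), via bicyclic C8 radical 12 (not isolated)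
Conditions: Mn(OAc)3·2H2O (2.2 equiv), Cu(OAc)2·H2O (1.0 equiv, reoxidised in the flask by Mn(OAc)3), degassed AcOH, 25 °C
Reagents that add atoms: none
Why: Mn(OAc)3 oxidises the enol form of 9 to the electrophilic tertiary radical 10, which adds through a chair in the 6-endo-trig mode to C5 of the (E)-C5=C10 alkene and closes ring A (C4–C5 bond); the tertiary radical 11 adds in the same mode to C9 of the (E)-C8=C9 alkene and closes ring B (C9–C10 bond), and Cu(OAc)2 turns radical 12 into an alkylcopper species that loses a C17 hydrogen to give the exocyclic alkene. The closest known reaction type is the oxidative free-radical polyene cyclisation of 2-methyl-3-oxo-6-enoates with Mn(OAc)3 and Cu(OAc)2, which gives trans-fused 1-methyl-2-oxodecalin-1-carboxylates of the podocarpate type and is also known for 8-phenylmenthyl esters. C5 and C10 follow from the (E) geometry of C5=C10 in the chair (5α-H, 10β-methyl, trans ring fusion), and C9 from the (E) geometry of C8=C9, which keeps C11 equatorial (9α-H). C4 is set relative to C5 by the geometry of the enol radical: without a chelating Lewis acid the ester lies cis to C2 and becomes axial (4β, the future C19), which is why no lanthanide triflate is added, since chelation of both carbonyl groups would turn the ester toward the ketone oxygen and make it equatorial. The absolute configuration rests on the 8-phenylmenthyl group, whose phenyl ring covers one face of the planar radical 10, and the minor facial isomer is a diastereomer that can be removed. The step needs 6-endo over 5-exo closure twice (secured by the methyl groups on C10 and C8), ring B closure faster than oxidation of 11 (secured by the chair-preorganised tether), exocyclic over endocyclic elimination (the usual course of alkylcopper intermediates) and face selectivity at C4 (auxiliary).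

Step 7
Reactants: 13 (1R,2S,5R)-5-methyl-2-(2-phenylpropan-2-yl)cyclohexyl (1R,4aR,5S,8aR)-1,4a-dimethyl-6-methylidene-2-oxo-5-(prop-2-en-1-yl)decahydronaphthalene-1-carboxylate
Product: 16 (1R,2S,5R)-5-methyl-2-(2-phenylpropan-2-yl)cyclohexyl (1S,4aR,5S,8aR)-1,4a-dimethyl-6-methylidene-5-(prop-2-en-1-yl)decahydronaphthalene-1-carboxylate, via tosylhydrazone 14 (not isolated), via alkyldiazene 15 (not isolated)
Conditions: TsNHNH2, EtOH, 70 °C; evaporation; catecholborane, CHCl3, 0 °C to rt; NaOAc·3H2O, reflux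
Reagents that add atoms: none
Why: Caglioti-type deoxygenation (hydride addition of catecholborane to the tosylhydrazone, then acetate-induced loss of sulfinate and of N2 from the diazene) should remove the C3 oxygen without strong acid or base, so that the ester and both alkenes persist and no stereocentre is touched.

Step 8
Reactants: 16 (1R,2S,5R)-5-methyl-2-(2-phenylpropan-2-yl)cyclohexyl (1S,4aR,5S,8aR)-1,4a-dimethyl-6-methylidene-5-(prop-2-en-1-yl)decahydronaphthalene-1-carboxylate
Product: 17 [(1S,4aR,5S,8aR)-1,4a-dimethyl-6-methylidene-5-(prop-2-en-1-yl)decahydronaphthalen-1-yl]methanol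
Conditions: LiAlH4 (3 equiv), THF, 65 °C; aqueous NaOH work-up; 6 recovered
Reagents that add atoms: none
Why: LiAlH4 reduces the hindered neopentyl ester to the C19 alcohol and frees the auxiliary for recovery, the isolated alkenes being inert to hydride.

Step 9
Reactants: 17 [(1S,4aR,5S,8aR)-1,4a-dimethyl-6-methylidene-5-(prop-2-en-1-yl)decahydronaphthalen-1-yl]methanol
Product: 19 (1S,4aR,5S,8aR)-1,4a-dimethyl-6-methylidene-5-(prop-2-en-1-yl)decahydronaphthalene-1-carboxylic acid, via aldehyde 18 (not isolated)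
Conditions: CrO3, H2SO4, H2O, acetone, 0 °C
Reagents that add atoms: water O
Why: Jones oxidation takes the neopentyl primary alcohol through the aldehyde hydrate to the C19 acid at 0 °C without touching the alkenes, and doing so before C17 is oxygenated makes a protecting group unnecessary.

Step 10
Reactants: 19 (1S,4aR,5S,8aR)-1,4a-dimethyl-6-methylidene-5-(prop-2-en-1-yl)decahydronaphthalene-1-carboxylic acid
Product: 20 (1R,2R,4aR,5S,8aS)-5,8a-dimethyl-1-(prop-2-en-1-yl)octahydro-1H-spiro[naphthalene-2,2'-oxirane]-5-carboxylic acid (8α,17-epoxide, oxygen anti to the angular methyl group)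
Conditions: mCPBA (1.05 equiv), NaHCO3, CH2Cl2, 0 °C
Reagents that add atoms: 3-chloroperoxybenzoic acid OOC(=O)c1cccc(Cl)c1
Why: Prilezhaev epoxidation should take the more electron-rich 1,1-disubstituted exocyclic alkene in preference to the monosubstituted allyl alkene and approach from the α face, away from the axial C20 methyl group; either epoxide face would in any case converge in step 11.

Step 11
Reactants: 20 (1R,2R,4aR,5S,8aS)-5,8a-dimethyl-1-(prop-2-en-1-yl)octahydro-1H-spiro[naphthalene-2,2'-oxirane]-5-carboxylic acid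
Product: 21 (1S,4aR,5S,6R,8aR)-6-formyl-1,4a-dimethyl-5-(prop-2-en-1-yl)decahydronaphthalene-1-carboxylic acid
Conditions: BF3·OEt2 (0.5 equiv), CH2Cl2, −78 to 0 °C
Reagents that add atoms: none
Why: Meinwald rearrangement, in which BF3 opens the epoxide at the tertiary C8–O bond and a C17 hydride shifts to C8 on the face opposite to the departing oxygen, should give the aldehyde with 8β-H and the formyl group equatorial (8α), which is also the thermodynamic epimer, so that any enolisation converges on it.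

Step 12
Reactants: 21 (1S,4aR,5S,6R,8aR)-6-formyl-1,4a-dimethyl-5-(prop-2-en-1-yl)decahydronaphthalene-1-carboxylic acid
Product: 22 (1S,4aR,5S,6R,8aR)-6-(hydroxymethyl)-1,4a-dimethyl-5-(prop-2-en-1-yl)decahydronaphthalene-1-carboxylic acid
Conditions: NaBH4, MeOH, 0 °C; then aqueous HCl to pH 3
Reagents that add atoms: none
Why: chemoselective borohydride reduction of the aldehyde gives the C17 alcohol and fixes C8, while the carboxylate and the alkene do not react.

Step 13
Reactants: 22 (1S,4aR,5S,6R,8aR)-6-(hydroxymethyl)-1,4a-dimethyl-5-(prop-2-en-1-yl)decahydronaphthalene-1-carboxylic acid; 23 3-methylideneoxolan-2-one (α-methylene-γ-butyrolactone)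
Product: 24 (1S,4aR,5S,6R,8aR)-6-(hydroxymethyl)-1,4a-dimethyl-5-[(2E)-2-(2-oxooxolan-3-ylidene)ethyl]decahydronaphthalene-1-carboxylic acid
Conditions: second-generation Hoveyda–Grubbs catalyst (5 mol %), 2,6-dichloro-1,4-benzoquinone (10 mol %), 23 (4 equiv), CH2Cl2, 40 °C
Reagents that add atoms: none
Why: cross-metathesis of the monosubstituted alkene with the 1,1-disubstituted alkene of 23 forms the C12=C13 bond as the (E)-alkylidene lactone with loss of ethene; the quinone suppresses alkene migration, and free hydroxyl and carboxyl groups are tolerated.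

Step 14
Reactants: 24 (1S,4aR,5S,6R,8aR)-6-(hydroxymethyl)-1,4a-dimethyl-5-[(2E)-2-(2-oxooxolan-3-ylidene)ethyl]decahydronaphthalene-1-carboxylic acid
Product: 25 (1S,4aR,5S,6R,8aR)-6-(hydroxymethyl)-1,4a-dimethyl-5-[2-(2-oxo-2,5-dihydrofuran-3-yl)ethyl]decahydronaphthalene-1-carboxylic acid (target)
Conditions: RhCl3·3H2O (10 mol %), EtOH, 80 °C
Reagents that add atoms: none
Why: rhodium hydride-mediated alkene isomerisation (addition–elimination) moves the exocyclic C12=C13 double bond into the ring to the more stable endocyclic butenolide (C13=C14), a known isomerisation of α-alkylidene butyrolactones that involves no stereocentre and gives the target.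

**Compound list**

1 | geranyl acetate [(2E)-3,7-dimethylocta-2,6-dien-1-yl acetate] | CC(=O)OC/C=C(\C)CCC=C(C)C | starting material
2 | (2E,6E)-8-hydroxy-3,7-dimethylocta-2,6-dien-1-yl acetate | CC(=O)OC/C=C(\C)CC/C=C(\C)CO | intermediate
3 | (2E,6E)-2,6-dimethyldeca-2,6,9-trien-1-ol | C=CC/C=C(\C)CC/C=C(\C)CO | intermediate
4 | (2E,6E)-1-bromo-2,6-dimethyldeca-2,6,9-triene | C=CC/C=C(\C)CC/C=C(\C)CBr | intermediate
5 | ethyl 2-methyl-3-oxobutanoate | CCOC(=O)C(C)C(C)=O | starting material
6 | (1R,2S,5R)-5-methyl-2-(2-phenylpropan-2-yl)cyclohexan-1-ol [(−)-8-phenylmenthol] | O[C@@H]1C[C@H](C)CC[C@H]1C(C)(C)c1ccccc1 | starting material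
7 | (1R,2S,5R)-5-methyl-2-(2-phenylpropan-2-yl)cyclohexyl 2-methyl-3-oxobutanoate (both C2 epimers) | CC(=O)C(C)C(=O)O[C@@H]1C[C@H](C)CC[C@H]1C(C)(C)c1ccccc1 | intermediate
8 | sodium lithium dienolate of 7 (dianion at the α-carbon and the terminal methyl carbon) | [Na+].[Li+].C=C([O-])C(C)=C([O-])O[C@@H]1C[C@H](C)CC[C@H]1C(C)(C)c1ccccc1 | intermediate
9 | (1R,2S,5R)-5-methyl-2-(2-phenylpropan-2-yl)cyclohexyl (6E,10E)-2,6,10-trimethyl-3-oxotetradeca-6,10,13-trienoate (both C2 epimers) | CC(C(=O)CC/C(C)=C/CC/C(C)=C/CC=C)C(=O)O[C@@H]1C[C@H](C)CC[C@H]1C(C)(C)c1ccccc1 | intermediate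
10 | C4 radical of 9 (2-yl radical, planar, flanked by the ketone and the ester) | C[C](C(=O)CC/C(C)=C/CC/C(C)=C/CC=C)C(=O)O[C@@H]1C[C@H](C)CC[C@H]1C(C)(C)c1ccccc1 | intermediate
11 | monocyclic C10 radical: ring A closed, 8-phenylmenthyl (1R,6R)-1,5-dimethyl-6-[(3E)-3-methylhepta-3,6-dien-1-yl]-2-oxocyclohexane-1-carboxylate with the radical at ring carbon 5 | C[C]1CCC(=O)[C@](C)(C(=O)O[C@@H]2C[C@H](C)CC[C@H]2C(C)(C)c2ccccc2)[C@@H]1CC/C(C)=C/CC=C | intermediate
12 | bicyclic C8 radical: trans-decalin of 13 with a methyl group and the radical at C8 in place of the methylidene group | C[C@]12CCC(=O)[C@](C)(C(=O)O[C@@H]3C[C@H](C)CC[C@H]3C(C)(C)c3ccccc3)[C@@H]1CC[C](C)[C@@H]2CC=C | intermediate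
13 | (1R,2S,5R)-5-methyl-2-(2-phenylpropan-2-yl)cyclohexyl (1R,4aR,5S,8aR)-1,4a-dimethyl-6-methylidene-2-oxo-5-(prop-2-en-1-yl)decahydronaphthalene-1-carboxylate | C[C@]12CCC(=O)[C@](C)(C(=O)O[C@@H]3C[C@H](C)CC[C@H]3C(C)(C)c3ccccc3)[C@@H]1CCC(=C)[C@@H]2CC=C | intermediate
14 | tosylhydrazone of 13: (1R,2S,5R)-5-methyl-2-(2-phenylpropan-2-yl)cyclohexyl (1R,4aR,5S,8aR)-1,4a-dimethyl-6-methylidene-2-[2-(4-methylbenzenesulfonyl)hydrazinylidene]-5-(prop-2-en-1-yl)decahydronaphthalene-1-carboxylate | C[C@]12CCC(=NNS(=O)(=O)c3ccc(C)cc3)[C@](C)(C(=O)O[C@@H]3C[C@H](C)CC[C@H]3C(C)(C)c3ccccc3)[C@@H]1CCC(=C)[C@@H]2CC=C | intermediate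
15 | alkyldiazene: (1R,2S,5R)-5-methyl-2-(2-phenylpropan-2-yl)cyclohexyl (1R,4aR,5S,8aR)-2-diazenyl-1,4a-dimethyl-6-methylidene-5-(prop-2-en-1-yl)decahydronaphthalene-1-carboxylate (mixture at C2 of the ring) | C[C@]12CCC(N=N)[C@](C)(C(=O)O[C@@H]3C[C@H](C)CC[C@H]3C(C)(C)c3ccccc3)[C@@H]1CCC(=C)[C@@H]2CC=C | intermediate
16 | (1R,2S,5R)-5-methyl-2-(2-phenylpropan-2-yl)cyclohexyl (1S,4aR,5S,8aR)-1,4a-dimethyl-6-methylidene-5-(prop-2-en-1-yl)decahydronaphthalene-1-carboxylate | C[C@]12CCC[C@](C)(C(=O)O[C@@H]3C[C@H](C)CC[C@H]3C(C)(C)c3ccccc3)[C@@H]1CCC(=C)[C@@H]2CC=C | intermediate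
17 | [(1S,4aR,5S,8aR)-1,4a-dimethyl-6-methylidene-5-(prop-2-en-1-yl)decahydronaphthalen-1-yl]methanol | C[C@]12CCC[C@](C)(CO)[C@@H]1CCC(=C)[C@@H]2CC=C | intermediate
18 | (1S,4aR,5S,8aR)-1,4a-dimethyl-6-methylidene-5-(prop-2-en-1-yl)decahydronaphthalene-1-carbaldehyde | C[C@]12CCC[C@](C)(C=O)[C@@H]1CCC(=C)[C@@H]2CC=C | intermediate
19 | (1S,4aR,5S,8aR)-1,4a-dimethyl-6-methylidene-5-(prop-2-en-1-yl)decahydronaphthalene-1-carboxylic acid | C[C@]12CCC[C@](C)(C(=O)O)[C@@H]1CCC(=C)[C@@H]2CC=C | intermediate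
20 | (1R,2R,4aR,5S,8aS)-5,8a-dimethyl-1-(prop-2-en-1-yl)octahydro-1H-spiro[naphthalene-2,2'-oxirane]-5-carboxylic acid (8α,17-epoxide) | C[C@]12CCC[C@](C)(C(=O)O)[C@@H]1CC[C@@]3(OC3)[C@@H]2CC=C | intermediate
21 | (1S,4aR,5S,6R,8aR)-6-formyl-1,4a-dimethyl-5-(prop-2-en-1-yl)decahydronaphthalene-1-carboxylic acid | C[C@]12CCC[C@](C)(C(=O)O)[C@@H]1CC[C@@H](C=O)[C@@H]2CC=C | intermediate
22 | (1S,4aR,5S,6R,8aR)-6-(hydroxymethyl)-1,4a-dimethyl-5-(prop-2-en-1-yl)decahydronaphthalene-1-carboxylic acid | C[C@]12CCC[C@](C)(C(=O)O)[C@@H]1CC[C@@H](CO)[C@@H]2CC=C | intermediate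
23 | 3-methylideneoxolan-2-one (α-methylene-γ-butyrolactone) | C=C1CCOC1=O | starting material
24 | (1S,4aR,5S,6R,8aR)-6-(hydroxymethyl)-1,4a-dimethyl-5-[(2E)-2-(2-oxooxolan-3-ylidene)ethyl]decahydronaphthalene-1-carboxylic acid | C[C@]12CCC[C@](C)(C(=O)O)[C@@H]1CC[C@@H](CO)[C@@H]2C/C=C1\CCOC1=O | intermediate
25 | (1S,4aR,5S,6R,8aR)-6-(hydroxymethyl)-1,4a-dimethyl-5-[2-(2-oxo-2,5-dihydrofuran-3-yl)ethyl]decahydronaphthalene-1-carboxylic acid | C[C@]12CCC[C@](C)(C(=O)O)[C@@H]1CC[C@@H](CO)[C@@H]2CCC1=CCOC1=O | target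

Total step count: 14. Longest linear sequence: 13 steps (steps 1–3 and 5–14, from geranyl acetate).

Steps most likely to fail

Step 6. What may go wrong: the auxiliary may give insufficient face selectivity at C4 under non-chelating conditions, so that too much of the enantiomeric decalin series forms. The fallback introduces the absolute configuration by resolution; it sets out from 5 and 4 and comes back at 19. Dianion alkylation of 5 with 4 (NaH, nBuLi, THF) would give ethyl (6E,10E)-2,6,10-trimethyl-3-oxotetradeca-6,10,13-trienoate F1. The same Mn(OAc)3/Cu(OAc)2 bicyclisation would give racemic ethyl (1R*,4aR*,5S*,8aR*)-1,4a-dimethyl-6-methylidene-2-oxo-5-(prop-2-en-1-yl)decahydronaphthalene-1-carboxylate F2. The tosylhydrazone/catecholborane sequence would give the racemic ethyl ester without the C3 oxygen F3, LiAlH4 the racemic C19 alcohol F4, and Jones oxidation the racemic acid F5. Crystallisation with 1-phenylethanamine (whichever enantiomer gives the less soluble salt of the wanted acid) would give the 1-phenylethanaminium salt of the (1S,4aR,5S,8aR) acid F6, from which dilute HCl would release 19.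

Step 7. What may go wrong: condensation of the sulfonyl hydrazide with the C3 ketone, which is shielded by the quaternary C4 and the bulky ester, may be slow or incomplete. The fallback removes the oxygen by radical deoxygenation (Barton–McCombie); it sets out from 13 and comes back at 16. NaBH4 (MeOH/THF, 0 °C) would give the 3β-alcohol, 8-phenylmenthyl (1R,2S,4aR,5S,8aR)-2-hydroxy-1,4a-dimethyl-6-methylidene-5-(prop-2-en-1-yl)decahydronaphthalene-1-carboxylate F7. NaH, CS2 and MeI would give its O-alkyl S-methyl dithiocarbonate F8, and Bu3SnH with AIBN in toluene at 110 °C would give 16.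

Step 11. What may go wrong: the C8 cation may lose a proton from C7 or C9 to give allylic alcohols instead of undergoing the 1,2-hydride shift. The fallback makes that elimination deliberate and reaches the aldehyde by oxidation and conjugate reduction; it sets out from 20 and comes back at 21. LiNEt2 (excess, the carboxylate forming first; THF, reflux) would give the allylic alcohol, (1S,4aR,5R,8aR)-6-(hydroxymethyl)-1,4a-dimethyl-5-(prop-2-en-1-yl)-1,2,3,4,4a,5,8,8a-octahydronaphthalene-1-carboxylic acid F9. MnO2 in CH2Cl2 would give the enal, (1S,4aR,5R,8aR)-6-formyl-1,4a-dimethyl-5-(prop-2-en-1-yl)-1,2,3,4,4a,5,8,8a-octahydronaphthalene-1-carboxylic acid F10. Conjugate reduction of its sodium salt with [(Ph3P)CuH]6 in THF, followed by aqueous work-up with thermodynamic protonation at C8, would give 21.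

Further compounds

F1 | step 6 | ethyl (6E,10E)-2,6,10-trimethyl-3-oxotetradeca-6,10,13-trienoate | CCOC(=O)C(C)C(=O)CC/C(C)=C/CC/C(C)=C/CC=C
F2 | step 6 | racemic ethyl (1R*,4aR*,5S*,8aR*)-1,4a-dimethyl-6-methylidene-2-oxo-5-(prop-2-en-1-yl)decahydronaphthalene-1-carboxylate | C[C@]12CCC(=O)[C@](C)(C(=O)OCC)[C@@H]1CCC(=C)[C@@H]2CC=C.C[C@@]12CCC(=O)[C@@](C)(C(=O)OCC)[C@H]1CCC(=C)[C@H]2CC=C
F3 | step 6 | racemic ethyl (1S*,4aR*,5S*,8aR*)-1,4a-dimethyl-6-methylidene-5-(prop-2-en-1-yl)decahydronaphthalene-1-carboxylate | C[C@]12CCC[C@](C)(C(=O)OCC)[C@@H]1CCC(=C)[C@@H]2CC=C.C[C@@]12CCC[C@@](C)(C(=O)OCC)[C@H]1CCC(=C)[C@H]2CC=C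
F4 | step 6 | racemic [(1S*,4aR*,5S*,8aR*)-1,4a-dimethyl-6-methylidene-5-(prop-2-en-1-yl)decahydronaphthalen-1-yl]methanol | C[C@]12CCC[C@](C)(CO)[C@@H]1CCC(=C)[C@@H]2CC=C.C[C@@]12CCC[C@@](C)(CO)[C@H]1CCC(=C)[C@H]2CC=C
F5 | step 6 | racemic (1S*,4aR*,5S*,8aR*)-1,4a-dimethyl-6-methylidene-5-(prop-2-en-1-yl)decahydronaphthalene-1-carboxylic acid | C[C@]12CCC[C@](C)(C(=O)O)[C@@H]1CCC(=C)[C@@H]2CC=C.C[C@@]12CCC[C@@](C)(C(=O)O)[C@H]1CCC(=C)[C@H]2CC=C
F6 | step 6 | 1-phenylethanaminium (1S,4aR,5S,8aR)-1,4a-dimethyl-6-methylidene-5-(prop-2-en-1-yl)decahydronaphthalene-1-carboxylate (the structure does not show the hand of the amine) | C[C@]12CCC[C@](C)(C(=O)[O-])[C@@H]1CCC(=C)[C@@H]2CC=C.CC([NH3+])c1ccccc1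
F7 | step 7 | (1R,2S,5R)-5-methyl-2-(2-phenylpropan-2-yl)cyclohexyl (1R,2S,4aR,5S,8aR)-2-hydroxy-1,4a-dimethyl-6-methylidene-5-(prop-2-en-1-yl)decahydronaphthalene-1-carboxylate | C[C@]12CC[C@H](O)[C@](C)(C(=O)O[C@@H]3C[C@H](C)CC[C@H]3C(C)(C)c3ccccc3)[C@@H]1CCC(=C)[C@@H]2CC=C
F8 | step 7 | O-alkyl S-methyl dithiocarbonate (xanthate) of F7 at the C2 oxygen of the ring | C[C@]12CC[C@H](OC(=S)SC)[C@](C)(C(=O)O[C@@H]3C[C@H](C)CC[C@H]3C(C)(C)c3ccccc3)[C@@H]1CCC(=C)[C@@H]2CC=C
F9 | step 11 | (1S,4aR,5R,8aR)-6-(hydroxymethyl)-1,4a-dimethyl-5-(prop-2-en-1-yl)-1,2,3,4,4a,5,8,8a-octahydronaphthalene-1-carboxylic acid | C[C@]12CCC[C@](C)(C(=O)O)[C@@H]1CC=C(CO)[C@@H]2CC=C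
F10 | step 11 | (1S,4aR,5R,8aR)-6-formyl-1,4a-dimethyl-5-(prop-2-en-1-yl)-1,2,3,4,4a,5,8,8a-octahydronaphthalene-1-carboxylic acid | C[C@]12CCC[C@](C)(C(=O)O)[C@@H]1CC=C(C=O)[C@@H]2CC=C
A1 | direct plan | (2E,6R,7S,8E)-6-{[(tert-butyldiphenylsilyl)oxy]methyl}-7-ethenyl-8-methylundeca-2,8,10-trienal | O=C/C=C/CC[C@@H](CO[Si](c1ccccc1)(c1ccccc1)C(C)(C)C)[C@H](C=C)/C(C)=C/C=C
A2 | direct plan | (1R,4aS,5S,6R,8aS)-6-{[(tert-butyldiphenylsilyl)oxy]methyl}-5-ethenyl-4a-methyl-1,2,4a,5,6,7,8,8a-octahydronaphthalene-1-carbaldehyde | C[C@]12C=CC[C@@H](C=O)[C@@H]1CC[C@@H](CO[Si](c3ccccc3)(c3ccccc3)C(C)(C)C)[C@@H]2C=C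
A3 | direct plan | (1S,4aR,5S,6R,8aR)-6-{[(tert-butyldiphenylsilyl)oxy]methyl}-5-ethenyl-1,4a-dimethyl-1,2,4a,5,6,7,8,8a-octahydronaphthalene-1-carbaldehyde | C[C@]12C=CC[C@](C)(C=O)[C@@H]1CC[C@@H](CO[Si](c3ccccc3)(c3ccccc3)C(C)(C)C)[C@@H]2C=C
A4 | direct plan | (1S,4aR,5S,6R,8aR)-6-{[(tert-butyldiphenylsilyl)oxy]methyl}-1,4a-dimethyl-5-[2-(2-oxo-2,5-dihydrofuran-3-yl)ethyl]-1,2,4a,5,6,7,8,8a-octahydronaphthalene-1-carboxylic acid | C[C@]12C=CC[C@](C)(C(=O)O)[C@@H]1CC[C@@H](CO[Si](c3ccccc3)(c3ccccc3)C(C)(C)C)[C@@H]2CCC1=CCOC1=O
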